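If X and Q reach you as two peaks and you want their ratio at a given time, count how many times Q has halved by then.

- red: G 7.5 mM; run made earlier
- flask: G 5.0 mM; time 6.0 min

- red (time / s: X / %, Q / %): 10.0: 9.9, 6.1; 15.0: 12.0, 3.4; 40.0: 13.1, 0.3

(scatter of a reading: 0.5 percentage points)

- share of X in X plus Q at 0.80 s
- share of X in X plus Q at 6.0 min



How fast does Q halve? In the red run Q falls from 6.1% at 10.0 s to 3.4% at 15.0 s, so it halves every 5.93 s: this is the half-life of Q's fall, the time of one halving of the Q peak. Treat it as a rough reading, given the scatter of 0.5 percentage points. Run on to 40.0 s, it leaves 0.183% of Q; the reading is 0.3%.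

How far has the flask got at 0.80 s? The count is 0.135, so the fall of Q has not finished one halving and the early share, the selectivity, shows how X and Q are first made.

What can be said of that share? In the red run it reads 61.9% at 10.0 s and climbs to 77.9% at 15.0 s. Carry that trend over to the flask and commit to an early share below the first reading; this is an estimate, not a bound, and the readings give no firmer number.

And at 6.0 min? The count is 60.7, and the red run already reads 97.8% at 40.0 s, so commit to a share just under 100%.

The forecast gives 25% and 99%, and calls its early value “a long extrapolation and very uncertain”.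

The flask gives 18.7% at 0.80 s, less than the first red reading, and 99.8% at 6.0 min.

    G + Z → L (k = 130 M⁻¹ s⁻¹)
    Z → D (k = 0.310 s⁻¹)
    G → Z (k = 0.370 s⁻¹)
    Q → J (k = 0.0470 s⁻¹)
    Z ⇌ Q (K = 1.10, k = 0.560 s⁻¹)
    Z ⇌ X (K = 150, k = 0.110 s⁻¹)

At 6.0 min, Q still stands at 0.0194% beside X at 12.2%. From 3.00 min to that time the count adds 30.4 halvings, yet Q goes from 0.0215% to 0.0194%. Count the same 60.7 in the neighbour flask with 12 mM of G: its share stands at 99.8%, with Q at 0.0133% beside X at 8.37%.

The earlier runs and the new flask stem from a simulated flask from invented constants; noise was put on by code.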